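Late in Monday's run the substrate's logarithmic loss L, the natural log of charged over remaining substrate (a straight line in time for a pseudo-first-order loss), slows from 0.00582 s⁻¹ to 0.00422 s⁻¹. This reads as free catalyst dying at about 0.0128 s⁻¹, a reading with wide scatter. Monday's run serves here because it charges less catalyst than the others.

| flask | substrate | gas phase | protic impurity | free catalyst | remark | time |
|---|---|---|---|---|---|---|
| Monday's | 0.034 M | 14 mM (held) | 5 mM | 15 mol% | run made earlier |  |
| Thursday's | 0.075 M | 14 mM (held) | 5 mM | 15 mol% | run made earlier |  |
| Friday's | 0.050 M | 14 mM (held) | 10 mM | 15 mol% | run made earlier |  |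
| flask | 0.050 M | 14 mM (held) | 5.00 mM | 15 mol% |  | 2.0 min |

| run | time / s | target / % | substrate / % |
|---|---|---|---|
| Monday's | 10.0 | 4.2 | 95.4 |
| Monday's | 12.0 | 5.4 | 93.9 |
| Monday's | 20.0 | 11.6 | 89.0 |
| Monday's | 40.0 | 23.0 | 77.4 |
| Monday's | 60.0 | 31.4 | 68.9 |
| Monday's | 90.0 | 39.9 | 60.7 |
| Thursday's | 10.0 | 7.7 | 92.2 |
| Thursday's | 20.0 | 17.1 | 82.1 |
| Thursday's | 30.0 | 26.2 | 73.6 |
| Thursday's | 50.0 | 40.3 | 59.8 |
| Thursday's | 80.0 | 54.1 | 45.7 |
| Thursday's | 90.0 | 57.3 | 42.6 |
| Friday's | 10.0 | 5.5 | 94.5 |
| Friday's | 15.0 | 9.2 | 90.1 |
| Friday's | 25.0 | 17.4 | 83.0 |
| Friday's | 50.0 | 33.4 | 67.5 |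
| Friday's | 90.0 | 47.7 | 52.3 |

(standard deviation of a reading: 0.3 percentage points)

- at the start none of the gas is dissolved
- reactions considered so far: gas phase <-> dissolved gas; substrate + dissolved gas + free catalyst -> free catalyst + target; free catalyst -> spent catalyst; dissolved gas + protic impurity -> quenched reagent

- blue: doubling the transfer coefficient of the gas phase, all else as stated
- violet: doubling the amount of free catalyst, all else as stated
- grey: doubling the saturation concentration of gas phase, all else as stated

- how much target there is at 2.0 min, in percent of the substrate charged
- the change that raises the amount of target at 2.0 min, in percent of the substrate charged most ("none" if none brings more than 2 percentage points) (blue / violet / grey / none)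
- amount of target at 2.0 min, in percent of the substrate charged, after violet

Friday's run has the flask's substrate and loading, but twice its impurity. Its late slope, 0.00638 s⁻¹, carried to its last reading and divided by the dying rate, gives the reach, the loss in L still to come from a given moment: 0.386. In this reckoning, with c(dissolved gas) taken as steady, the reach shrinks at the catalyst's dying rate. Friday's L of 0.648 at its last reading is therefore reckoned to end near 1.03, and to stand at 0.771 after 2.0 min. This reckoning commits to 53.8 % of target for the flask, taken as slightly low since Friday's run holds more impurity than the flask.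

Grey doubles c(dissolved gas) by hand, and with it L, giving 78.6 %. Violet doubles L too by hand, but it charges 15.0 mM of catalyst against Thursday's 11.2 mM, so the drop in L per substrate charged from Friday's last reading to Thursday's, in runs that also differ in impurity, is applied, giving 74.2 %. Blue, taken by hand as closing the gap from Friday's L per charge to Monday's, in runs that also differ in impurity, gives 58.3 %. Grey leads by hand.

The forecast gives 55.5 % (52 % to 59 %), 75 % after violet (70 % to 80 %) and grey as best, holding that “dissolved gas doubles, so the rate doubles”.

The flask gives 55.2 % of target and 76.8 % after violet; the gains are 5.9 percentage points for blue, 22 points for violet and 27 points for grey, so grey is best.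

    gas phase ⇌ dissolved gas, rate k1*(csat - [dissolved gas]) (kL = 0.130 s⁻¹)
    substrate + dissolved gas + free catalyst → free catalyst + target (k = 193 M⁻² s⁻¹)
    free catalyst → spent catalyst (k = 0.0148 s⁻¹)
    dissolved gas + protic impurity → quenched reagent (k = 7.77 M⁻¹ s⁻¹)

From the flask's 55.2 %, L is 0.803 and the reach left is 0.263, which puts the end at 65.6 % of target; after 20.0 min the flask holds 64.3 %, with free catalyst at 0 %. The neighbouring flask is read at 80 s instead. Running the reach backwards takes L to 0.627, which means 46.6 % of target. That neighbouring flask holds 46.7 % of target, with 53.3 % of substrate.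

The runs were computed for substances that don't exist; scatter was added.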